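The oxolane (O1, C2 aryl, C3, C4, C5) is cut at C4–C5 and O1–C5. The key step exploits two features of this ring: C5 is a bare OCH2 unit on C4, and H3 and H4 are cis, the pattern left when a hydrogen and a one-carbon unit add to the same face of a C3=C4 alkene. One hydroxyl-directed, rhodium-catalysed hydroformylation therefore forms C4–C5, sets C3 and C4 from the C2 carbinol and closes the ring as a lactol. Its precursor is the enantioenriched Z allylic alcohol ArCH(OH)–C(CH2OTBS)=CH–CH2Ar (Ar = 3,4,5-trimethoxyphenyl), built from propargyl alcohol, the benzyl chloride and an aryl Weinreb amide.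

Key step: step 6

Remark: the Weinreb amide used in step 4 is taken as a catalogue compound. Atom labels in the Why lines follow the oxolane numbering of the target, and TBS = tert-butyldimethylsilyl.

Step 1
Reactants: 1 propargyl alcohol; 2 3,4,5-trimethoxybenzyl chloride
Product: 4 4-(3,4,5-trimethoxyphenyl)but-2-yn-1-ol, via dimagnesium salt 3 (not isolated)
Conditions: 1 (1.2 equiv), EtMgBr (2.4 equiv), THF, 0 → 50 °C; CuCl (10 mol%), 2, 60 °C; 1 M HCl
Reagents that add atoms: none
Why: Copper-catalysed coupling of an alkynyl Grignard reagent with a benzylic halide: the alkynylcopper formed from 3 displaces the benzylic chloride at carbon while the hard magnesium alkoxide does not compete, so no hydroxyl protection is needed.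

Step 2
Reactants: 4 4-(3,4,5-trimethoxyphenyl)but-2-yn-1-ol
Product: 6 (Z)-2-iodo-4-(3,4,5-trimethoxyphenyl)but-2-en-1-ol, via stannane 5 (not isolated)
Conditions: [(C5Me5)RuCl]4 (2.5 mol%), Bu3SnH (1.05 equiv, slow addition), CH2Cl2, rt; then I2 (1.1 equiv), 0 °C; aq Na2S2O3, aq KF
Reagents that add atoms: iodine, II
Why: Hydroxyl-directed ruthenium-catalysed trans-hydrostannation followed by stereoretentive iododestannylation: the propargylic OH hydrogen-bonds to the Ru–Cl unit and steers tin to the proximal carbon while H is delivered anti, so tin and then iodine sit cis to the arylmethyl group, which fixes the Z geometry needed in step 6.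

Step 3
Reactants: 6 (Z)-2-iodo-4-(3,4,5-trimethoxyphenyl)but-2-en-1-ol
Product: 7 (Z)-tert-butyl{[2-iodo-4-(3,4,5-trimethoxyphenyl)but-2-en-1-yl]oxy}dimethylsilane
Conditions: TBSCl (1.2 equiv), imidazole (2 equiv), DMF, 0 °C → rt
Reagents that add atoms: tert-butyldimethylsilyl chloride, CC(C)(C)[Si](C)(C)Cl
Why: Standard imidazole-mediated silylation of a primary alcohol; the silyl ether keeps this oxygen from quenching the organolithium in step 4 and from competing with the C2 hydroxyl for the aldehyde in step 6.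

Step 4
Reactants: 7 (Z)-tert-butyl{[2-iodo-4-(3,4,5-trimethoxyphenyl)but-2-en-1-yl]oxy}dimethylsilane; 8 N-methoxy-N-methyl-3,4,5-trimethoxybenzamide
Product: 10 (Z)-2-[(tert-butyldimethylsilyloxy)methyl]-1,4-bis(3,4,5-trimethoxyphenyl)but-2-en-1-one, via alkenyllithium 9 (not isolated)
Conditions: t-BuLi (2.1 equiv), Et2O, −78 °C, 20 min; 8 (1.2 equiv) in THF, −78 → −40 °C; AcOH, −78 °C
Reagents that add atoms: none
Why: Iodine–lithium exchange with retention of alkene geometry and Weinreb ketone synthesis, which stops at the ketone; ether at −78 °C should keep 9 from O-to-C silyl migration, and the acidic quench protonates the liberated amine before it can add to the enone.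

Step 5
Reactants: 10 (Z)-2-[(tert-butyldimethylsilyloxy)methyl]-1,4-bis(3,4,5-trimethoxyphenyl)but-2-en-1-one
Product: 11 (1R,2Z)-2-[(tert-butyldimethylsilyloxy)methyl]-1,4-bis(3,4,5-trimethoxyphenyl)but-2-en-1-ol
Conditions: (R)-2-methyl-CBS-oxazaborolidine (0.3 equiv), catecholborane (1.8 equiv), toluene, −78 → −40 °C; MeOH, aq NaOH wash
Reagents that add atoms: none
Why: Corey–Bakshi–Shibata reduction: the planar conjugated aryl group is expected to act as the large substituent and the twisted alkenyl group as the small one, so the (R)-catalyst should deliver hydride to the Si face of the carbonyl and set the carbinol as R (the C2 configuration of the target; the descriptor changes only because the alkenyl group outranks aryl), while catecholborane at low temperature leaves the alkene alone.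

Step 6
Reactants: 11 (1R,2Z)-2-[(tert-butyldimethylsilyloxy)methyl]-1,4-bis(3,4,5-trimethoxyphenyl)but-2-en-1-ol
Product: 13 (3R,4R,5S)-4-[(tert-butyldimethylsilyloxy)methyl]-3-(3,4,5-trimethoxybenzyl)-5-(3,4,5-trimethoxyphenyl)oxolan-2-ol (both anomers), via hydroxy aldehyde 12 (not isolated)
Conditions: Rh(acac)(CO)2 (5 mol%), Ph2POMe (25 mol%), 4 Å MS, CO/H2 (1:1, 40 bar), THF, 70 °C
Reagents that add atoms: carbon monoxide, [C-]#[O+]
Why: Methyl diphenylphosphinite exchanges reversibly onto the C2 hydroxyl and holds the rhodium hydride on that face, so that H adds to C3 and Rh to the less substituted C4 in a syn hydrometalation through a six-membered Rh–P–O–C2–C3–C4 chelate, after which CO insertion and hydrogenolysis release aldehyde 12 (new C4–C5 bond). The closest known reaction types are the rhodium-catalysed hydroformylation of allylic alcohols to 2-hydroxyoxolanes and the hydroformylation of unsaturated alcohols through reversibly bound phosphinite directing groups. The ring closes by 5-exo-trig addition of the C2 hydroxyl to the formyl carbon (O1–C5). C3 and C4 are controlled by the C2 stereocentre: allylic 1,3-strain with the cis arylmethyl group keeps the C2–H in the alkene plane, which puts oxygen on one face and the aryl group on the other, and syn addition from the oxygen face of the Z alkene should give 3R,4R with H3 and H4 cis; the anomeric centre is uncontrolled and is erased in step 7. The step needs regioselectivity for formyl at C4 (secured by the chelate and by the reluctance to build a quaternary C3), face selectivity (secured by the bound catalyst and reinforced by the aryl group shielding the other face) and chemoselectivity over double-bond migration towards the arene (favoured by high CO pressure at moderate temperature).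

Step 7
Reactants: 13 (3R,4R,5S)-4-[(tert-butyldimethylsilyloxy)methyl]-3-(3,4,5-trimethoxybenzyl)-5-(3,4,5-trimethoxyphenyl)oxolan-2-ol
Product: 15 tert-butyldimethyl{[(2S,3R,4R)-4-(3,4,5-trimethoxybenzyl)-2-(3,4,5-trimethoxyphenyl)oxolan-3-yl]methoxy}silane, via oxocarbenium ion 14 (not isolated)
Conditions: Et3SiH (3 equiv), BF3·OEt2 (1.5 equiv), CH2Cl2, −78 °C; sat. NaHCO3 at −78 °C
Reagents that add atoms: none
Why: Ionic reduction of a lactol: BF3 ionises the anomeric hydroxyl to 14, which Et3SiH reduces to the C5 methylene, and at −78 °C neither the silyl ether nor the benzylic C2–O1 bond should ionise, the 2,3-trans arrangement being in any case the more stable one at C2.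

Step 8
Reactants: 15 tert-butyldimethyl{[(2S,3R,4R)-4-(3,4,5-trimethoxybenzyl)-2-(3,4,5-trimethoxyphenyl)oxolan-3-yl]methoxy}silane
Product: 16 [(2S,3R,4R)-4-(3,4,5-trimethoxybenzyl)-2-(3,4,5-trimethoxyphenyl)oxolan-3-yl]methanol (CNP0321241.1)
Conditions: Bu4NF (1.2 equiv), THF, 0 °C → rt
Reagents that add atoms: none
Why: Fluoride cleavage of the silyl ether, driven by the Si–F bond, under non-acidic conditions that leave the 2-aryloxolane and its three stereocentres untouched.

Compound list
1 | propargyl alcohol | C#CCO | starting material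
2 | 3,4,5-trimethoxybenzyl chloride | COc1cc(CCl)cc(OC)c1OC | starting material
3 | bromomagnesium 3-(bromomagnesio)prop-2-yn-1-olate (not isolated) | Br[Mg]C#CCO[Mg]Br | intermediate
4 | 4-(3,4,5-trimethoxyphenyl)but-2-yn-1-ol | COc1cc(CC#CCO)cc(OC)c1OC | intermediate
5 | (Z)-2-(tributylstannyl)-4-(3,4,5-trimethoxyphenyl)but-2-en-1-ol, tin cis to the arylmethyl group (not isolated) | COc1cc(C/C=C(/CO)[Sn](CCCC)(CCCC)CCCC)cc(OC)c1OC | intermediate
6 | (Z)-2-iodo-4-(3,4,5-trimethoxyphenyl)but-2-en-1-ol, iodine cis to the arylmethyl group | COc1cc(C/C=C(/CO)I)cc(OC)c1OC | intermediate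
7 | (Z)-tert-butyl{[2-iodo-4-(3,4,5-trimethoxyphenyl)but-2-en-1-yl]oxy}dimethylsilane | COc1cc(C/C=C(/CO[Si](C)(C)C(C)(C)C)I)cc(OC)c1OC | intermediate
8 | N-methoxy-N-methyl-3,4,5-trimethoxybenzamide | COc1cc(C(=O)N(C)OC)cc(OC)c1OC | starting material
9 | [(E)-1-(tert-butyldimethylsilyloxy)-4-(3,4,5-trimethoxyphenyl)but-2-en-2-yl]lithium, lithium cis to the arylmethyl group (not isolated) | COc1cc(C/C=C(/CO[Si](C)(C)C(C)(C)C)[Li])cc(OC)c1OC | intermediate
10 | (Z)-2-[(tert-butyldimethylsilyloxy)methyl]-1,4-bis(3,4,5-trimethoxyphenyl)but-2-en-1-one, carbonyl cis to the arylmethyl group | COc1cc(C/C=C(/CO[Si](C)(C)C(C)(C)C)C(=O)c2cc(OC)c(OC)c(OC)c2)cc(OC)c1OC | intermediate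
11 | (1R,2Z)-2-[(tert-butyldimethylsilyloxy)methyl]-1,4-bis(3,4,5-trimethoxyphenyl)but-2-en-1-ol | COc1cc(C/C=C(/CO[Si](C)(C)C(C)(C)C)[C@H](O)c2cc(OC)c(OC)c(OC)c2)cc(OC)c1OC | intermediate
12 | (2R,3R,4S)-3-[(tert-butyldimethylsilyloxy)methyl]-4-hydroxy-2-(3,4,5-trimethoxybenzyl)-4-(3,4,5-trimethoxyphenyl)butanal (not isolated) | COc1cc(C[C@@H](C=O)[C@H](CO[Si](C)(C)C(C)(C)C)[C@H](O)c2cc(OC)c(OC)c(OC)c2)cc(OC)c1OC | intermediate
13 | (3R,4R,5S)-4-[(tert-butyldimethylsilyloxy)methyl]-3-(3,4,5-trimethoxybenzyl)-5-(3,4,5-trimethoxyphenyl)oxolan-2-ol, anomers interconvert, one drawn | COc1cc(C[C@H]2[C@@H](O)O[C@H](c3cc(OC)c(OC)c(OC)c3)[C@H]2CO[Si](C)(C)C(C)(C)C)cc(OC)c1OC | intermediate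
14 | (2S,3R,4R)-3-[(tert-butyldimethylsilyloxy)methyl]-4-(3,4,5-trimethoxybenzyl)-2-(3,4,5-trimethoxyphenyl)-3,4-dihydro-2H-furan-1-ium (not isolated) | COc1cc(C[C@H]2C=[O+][C@H](c3cc(OC)c(OC)c(OC)c3)[C@H]2CO[Si](C)(C)C(C)(C)C)cc(OC)c1OC | intermediate
15 | tert-butyldimethyl{[(2S,3R,4R)-4-(3,4,5-trimethoxybenzyl)-2-(3,4,5-trimethoxyphenyl)oxolan-3-yl]methoxy}silane | COc1cc(C[C@H]2CO[C@H](c3cc(OC)c(OC)c(OC)c3)[C@H]2CO[Si](C)(C)C(C)(C)C)cc(OC)c1OC | intermediate
16 | [(2S,3R,4R)-4-(3,4,5-trimethoxybenzyl)-2-(3,4,5-trimethoxyphenyl)oxolan-3-yl]methanol | COc1cc(C[C@H]2CO[C@H](c3cc(OC)c(OC)c(OC)c3)[C@H]2CO)cc(OC)c1OC | target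

Total step count: 8. Longest linear sequence: 8 steps (1 to 16).

Steps most likely to fail

Step 6. Hydrometalation of the hindered trisubstituted alkene may be slow. β-Hydride elimination from the C4 rhodium alkyl may move the double bond into conjugation with the arene and lead to formylation elsewhere. The allylic alcohol may isomerise to the saturated ketone. Face control may be lost if the phosphinite exchanges too slowly onto the hindered C2 hydroxyl. The fallback binds the directing group covalently; it sets out from 11 and comes back at 15. Alcohol 11 is esterified with 2-(diphenylphosphanyl)benzoic acid (DCC, DMAP, CH2Cl2) to the (1R,2Z)-allylic 2-(diphenylphosphanyl)benzoate F1. Hydroformylation of F1 (Rh(acac)(CO)2, P(OPh)3, CO/H2 1:1, 40 bar, toluene, 70 °C) should deliver H and CHO syn from the ester-bearing face and give the 4-O-[2-(diphenylphosphanyl)benzoyl] derivative of the hydroxy aldehyde F2. i-Bu2AlH (CH2Cl2, −78 → 0 °C) reduces the aldehyde and cleaves the benzoate to the (1S,2R,3R)-1,4-diol F3. TsCl (1.1 equiv), pyridine and DMAP sulfonylate only the primary hydroxyl, and the primary monotosylate F4 closes in the same flask by 5-exo-tet attack of the C2 hydroxyl on C5, with retention at C2 because the C2–O bond is not touched, to give 15.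

Step 5. Hydride delivery may discriminate poorly, or in the opposite sense, between the aryl and alkenyl sides of the ketone, and hydroboration or Z to E drift of the enone may compete. The fallback creates the carbinol centre in the C–C bond-forming event; it sets out from 7 and comes back at 11. Iodide 7 is lithiated as in step 4 (t-BuLi, Et2O, −78 °C) and transmetalated with EtZnCl to the alkenyl(ethyl)zinc F5. Lithium halide is sequestered with N,N,N',N'-tetraethylethylenediamine. F5 is then added to 3,4,5-trimethoxybenzaldehyde in the presence of (2S)-3-exo-morpholinoisoborneol (10 mol%, toluene/hexane, 0 °C). This amino-alcohol-catalysed alkenylzinc addition is known for Z-trisubstituted allylic alcohols of this substitution pattern; transfer to the Si face of the aldehyde should give 11 directly.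

Step 7. The Lewis acid may ionise the benzylic C2–O1 bond, which would cause epimerisation at C2 or Friedel–Crafts closure onto the arylmethyl ring at C4, or it may strip the silyl ether before the reduction is complete. The fallback removes the anomeric oxygen by a radical path without acid; it sets out from 13 and comes back at 15. Lactol 13 is converted with N-(phenylselanyl)phthalimide and Bu3P (CH2Cl2, −20 °C) into the anomeric phenyl selenide F6. Bu3SnH with AIBN (toluene, 80 °C) then reduces the C5–Se bond through the oxolan-2-yl radical to 15.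

Further compounds
F1 | step 6 | (1R,2Z)-2-[(tert-butyldimethylsilyloxy)methyl]-1,4-bis(3,4,5-trimethoxyphenyl)but-2-en-1-yl 2-(diphenylphosphanyl)benzoate | COc1cc(C/C=C(/CO[Si](C)(C)C(C)(C)C)[C@H](OC(=O)c2ccccc2P(c2ccccc2)c2ccccc2)c2cc(OC)c(OC)c(OC)c2)cc(OC)c1OC
F2 | step 6 | (1S,2R,3R)-2-[(tert-butyldimethylsilyloxy)methyl]-3-formyl-4-(3,4,5-trimethoxyphenyl)-1-(3,4,5-trimethoxyphenyl)butyl 2-(diphenylphosphanyl)benzoate | COc1cc(C[C@@H](C=O)[C@H](CO[Si](C)(C)C(C)(C)C)[C@H](OC(=O)c2ccccc2P(c2ccccc2)c2ccccc2)c2cc(OC)c(OC)c(OC)c2)cc(OC)c1OC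
F3 | step 6 | (1S,2R,3R)-2-[(tert-butyldimethylsilyloxy)methyl]-3-(3,4,5-trimethoxybenzyl)-1-(3,4,5-trimethoxyphenyl)butane-1,4-diol | COc1cc(C[C@@H](CO)[C@H](CO[Si](C)(C)C(C)(C)C)[C@H](O)c2cc(OC)c(OC)c(OC)c2)cc(OC)c1OC
F4 | step 6 | (2R,3R,4S)-3-[(tert-butyldimethylsilyloxy)methyl]-4-hydroxy-2-(3,4,5-trimethoxybenzyl)-4-(3,4,5-trimethoxyphenyl)butyl 4-methylbenzenesulfonate | COc1cc(C[C@@H](COS(=O)(=O)c2ccc(C)cc2)[C@H](CO[Si](C)(C)C(C)(C)C)[C@H](O)c2cc(OC)c(OC)c(OC)c2)cc(OC)c1OC
F5 | step 5 | ethyl[(Z)-1-(tert-butyldimethylsilyloxy)-4-(3,4,5-trimethoxyphenyl)but-2-en-2-yl]zinc, zinc cis to the arylmethyl group | COc1cc(C/C=C(/CO[Si](C)(C)C(C)(C)C)[Zn]CC)cc(OC)c1OC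
F6 | step 7 | tert-butyldimethyl{[(2S,3R,4R)-5-(phenylselanyl)-4-(3,4,5-trimethoxybenzyl)-2-(3,4,5-trimethoxyphenyl)oxolan-3-yl]methoxy}silane, anomeric mixture | COc1cc(C[C@H]2C([Se]c3ccccc3)O[C@H](c3cc(OC)c(OC)c(OC)c3)[C@H]2CO[Si](C)(C)C(C)(C)C)cc(OC)c1OC
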